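**Retrosynthetic overview**
Labels: ring A (chlorinated) a1 C–OMe, a2 C–H, a3 C–CO2H, a4 C–OAr, a5 C–OH, a6 C–Cl; ring B b1 C–O, b2 C–H, b3 C–CH3, b4 C–H, b5 C–OH, b6 C–CO2H.
Feature used: the a1(O)–a6(Cl)–a5(O) segment of ring A is the aromatised form of a 2-chlorocyclohexane-1,3-dione. Its alpha carbon a4 carries the ring B aryloxy group and its neighbour a3 carries the carboxyl, so ring A can be grown saturated on the oxygen of ring B.
Disconnections, backwards: BCl3 unmasking (two tBu esters, b5–OMe); a1–O–CH3; loss of HCl from the a6,a6-dichloro-1,3-dione; then a6–a5 (Dieckmann) and a4–a3 (Michael), which open ring A to aryloxyacetate 5 and enone 8.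
The crowded b1–O–a4 ether is made early by phenol alkylation at an sp3 carbon. Ring B is bought; ring A is the only ring formed (step 5) and becomes aromatic in step 7.
The b6 carboxyl travels as a tert-butyl ester. A methyl ester ortho to the OCH2CO2Me arm would be acylated by the enolate (five-membered Dieckmann closure to a 3-hydroxybenzofuran-2-carboxylate) before any Michael addition.
Key step: step 5

Assumption: the target has no stereocentre and the diaryl ether axis is taken as freely rotating, so racemic intermediates are sufficient.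

Step 1
Reactants: 1 2,6-dihydroxy-4-methylbenzoic acid
Product: 2 tert-butyl 2,6-dihydroxy-4-methylbenzoate
Conditions: Cl3CC(=NH)OtBu (2.5 equiv), THF–CH2Cl2, 0 °C to rt
Reagents that add atoms: tert-butyl 2,2,2-trichloroacetimidate, CC(C)(C)OC(=N)C(Cl)(Cl)Cl
Why: Imidate esterification, in which the strongly acidic, doubly hydrogen-bonded acid protonates the imidate and its carboxylate captures the tert-butyl group, while the phenols stay untouched without a Lewis acid and the low temperature avoids decarboxylation.

Step 2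
Reactants: 2 tert-butyl 2,6-dihydroxy-4-methylbenzoate
Product: 3 tert-butyl 2-hydroxy-6-methoxy-4-methylbenzoate
Conditions: MeI (1.05 equiv), K2CO3 (1.1 equiv), acetone, rt to 40 °C
Reagents that add atoms: iodomethane, CI
Why: Williamson etherification of two equivalent phenols should stop after one methylation, because the remaining hydroxyl is held in a strong hydrogen bond to the ester carbonyl and reacts much more slowly.

Step 3
Reactants: 3 tert-butyl 2-hydroxy-6-methoxy-4-methylbenzoate; 4 methyl bromoacetate
Product: 5 tert-butyl 2-methoxy-6-(2-methoxy-2-oxoethoxy)-4-methylbenzoate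
Conditions: K2CO3 (2 equiv), DMF, 50 °C
Reagents that add atoms: none
Why: Williamson etherification with an activated alpha-bromo ester makes the hindered b1–O–a4 bond at an sp3 carbon, and carbonate is too weak to enolise the product toward the tert-butyl benzoate.

Step 4
Reactants: 6 methylglyoxal (40% aqueous solution); 7 tert-butyl (triphenylphosphoranylidene)acetate
Product: 8 tert-butyl (E)-4-oxopent-2-enoate
Conditions: CH2Cl2–H2O, 0 °C to rt
Reagents that add atoms: none
Why: Wittig olefination with a stabilised, water-tolerant ylide, which takes only the aldehyde carbonyl, leaves the ketone alone and should give the E alkene as stabilised ylides do.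

Step 5
Reactants: 5 tert-butyl 2-methoxy-6-(2-methoxy-2-oxoethoxy)-4-methylbenzoate; 8 tert-butyl (E)-4-oxopent-2-enoate
Product: 11 tert-butyl trans-2-[2-(tert-butoxycarbonyl)-3-methoxy-5-methylphenoxy]-3,5-dioxocyclohexane-1-carboxylate (racemic), via chelated lithium ester enolate 9 (not isolated), via acyclic Michael adduct 10 (not isolated)
Conditions: LiN(iPr)2 (commercial solution, 1.05 equiv), THF, −78 °C, 20 min; 8 (1.1 equiv), −78 to −30 °C; KOtBu (0.5 equiv, 1 M in tBuOH), −30 to 0 °C; cold 1 M HCl to pH 3
Reagents that add atoms: none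
Why: LiN(iPr)2 turns 5 into lithium enolate 9, which adds in Michael fashion to the olefinic carbon of 8 that is beta to the ketone (the carbon bearing CO2tBu) because the ketone is the stronger acceptor, so a4–a3 forms and 10 is left as its ketone enolate, while any 1,2-aldolate should revert on warming. The KOtBu/tBuOH pair then shuttles protons so that the terminal methyl ketone enolate (a6) is populated and acylates the methyl ester carbon a5 in a 6-exo-trig Dieckmann closure of ring A, and deprotonation of the acidic 1,3-dione pulls all equilibria forward. The closest known reaction type is the Michael–Dieckmann (Michael–Claisen) annulation of ester enolates with methyl enones that gives dimedone and related cyclohexane-1,3-diones. Only the methyl ester is an accessible acyl acceptor, because the tert-butyl ester on a3 blocks the five-membered closure of a6 onto it and the doubly ortho-flanked tert-butyl ester on b6 blocks the 5-exo attack of the enolate carbon that a methyl benzoate would suffer. The a4 and a3 centres are not set kinetically; a4 is alpha to a ketone and should equilibrate under the basic conditions to the trans (pseudo-diequatorial) isomer, and both centres vanish in step 7. E1cB loss of the aryloxide from an a3 ester enolate is held back by the small excess of base and by staying at or below 0 °C, since the product rests as its unreactive dione enolate.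

Step 6
Reactants: 11 tert-butyl trans-2-[2-(tert-butoxycarbonyl)-3-methoxy-5-methylphenoxy]-3,5-dioxocyclohexane-1-carboxylate
Product: 12 tert-butyl trans-4,4-dichloro-2-[2-(tert-butoxycarbonyl)-3-methoxy-5-methylphenoxy]-3,5-dioxocyclohexane-1-carboxylate (racemic; taken on crude after an aqueous wash)
Conditions: NCS (2.05 equiv), CH2Cl2, 0 °C to rt, dark
Reagents that add atoms: N-chlorosuccinimide, O=C1CCC(=O)N1Cl
Why: Electrophilic alpha-chlorination of an enolised 1,3-dione puts both chlorines on a6, the only doubly activated carbon, and neutral NCS is preferred to SO2Cl2 because it liberates no HCl (tert-butyl esters) and attacks the dialkoxyarene ring B far more slowly than the enol.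

Step 7
Reactants: 12 tert-butyl trans-4,4-dichloro-2-[2-(tert-butoxycarbonyl)-3-methoxy-5-methylphenoxy]-3,5-dioxocyclohexane-1-carboxylate
Product: 13 tert-butyl 2-[2-(tert-butoxycarbonyl)-3-methoxy-5-methylphenoxy]-4-chloro-3,5-dihydroxybenzoate
Conditions: Li2CO3 (1.5 equiv), LiCl (0.2 equiv), dry DMF, 60–80 °C; cold dilute HCl work-up
Reagents that add atoms: none
Why: Dehydrochlorinative aromatisation of a 2,2-dichlorocyclohexane-1,3-dione to a 2-chlororesorcinol, in which enolisation of a5 toward a4 followed by vinylogous loss of a3–H and one a6 chloride, or a chloride-catalysed shift of chlorine to a2 or a4 followed by 1,2-elimination, all lead to the same dienone that tautomerises to the arene, while the carbonate buffer spares the tert-butyl esters and a tertiary amine is avoided because it would be chlorinated.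

Step 8
Reactants: 13 tert-butyl 2-[2-(tert-butoxycarbonyl)-3-methoxy-5-methylphenoxy]-4-chloro-3,5-dihydroxybenzoate
Product: 14 tert-butyl 2-[2-(tert-butoxycarbonyl)-3-methoxy-5-methylphenoxy]-4-chloro-3-hydroxy-5-methoxybenzoate
Conditions: MeI (1.0 equiv), K2CO3 (1.0 equiv), DMF, 0 °C to rt
Reagents that add atoms: iodomethane, CI
Why: Williamson etherification under substrate control, since the a5 hydroxyl lies between a6–Cl and the doubly ortho-substituted aryloxy group on a4 and can hydrogen-bond to the b6 ester carbonyl, whereas the a1 hydroxyl has the open a2–H side and should take up the single equivalent of MeI.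

Step 9
Reactants: 14 tert-butyl 2-[2-(tert-butoxycarbonyl)-3-methoxy-5-methylphenoxy]-4-chloro-3-hydroxy-5-methoxybenzoate
Product: 15 2-(2-carboxy-3-hydroxy-5-methylphenoxy)-4-chloro-3-hydroxy-5-methoxybenzoic acid (target)
Conditions: BCl3 (1 M in CH2Cl2, 8 equiv), CH2Cl2, −78 to 0 °C; cold H2O–THF, extraction with EtOAc below rt
Reagents that add atoms: none
Why: Lewis acid dealkylation, in which BCl3 ionises both tert-butyl esters and, chelated between the b6 carboxyl oxygen and the b5 methoxy oxygen, removes only that ortho-carbonyl methyl ether, while the a1 methoxy group has no neighbouring carbonyl and should resist BCl3 at or below 0 °C.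

**Compound list**
1 | 2,6-dihydroxy-4-methylbenzoic acid | Cc1cc(O)c(C(=O)O)c(O)c1 | starting material
2 | tert-butyl 2,6-dihydroxy-4-methylbenzoate | Cc1cc(O)c(C(=O)OC(C)(C)C)c(O)c1 | intermediate
3 | tert-butyl 2-hydroxy-6-methoxy-4-methylbenzoate | COc1cc(C)cc(O)c1C(=O)OC(C)(C)C | intermediate
4 | methyl bromoacetate | COC(=O)CBr | starting material
5 | tert-butyl 2-methoxy-6-(2-methoxy-2-oxoethoxy)-4-methylbenzoate | COC(=O)COc1cc(C)cc(OC)c1C(=O)OC(C)(C)C | intermediate
6 | methylglyoxal | CC(=O)C=O | starting material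
7 | tert-butyl (triphenylphosphoranylidene)acetate | CC(C)(C)OC(=O)C=P(c1ccccc1)(c1ccccc1)c1ccccc1 | starting material
8 | tert-butyl (E)-4-oxopent-2-enoate | CC(=O)/C=C/C(=O)OC(C)(C)C | intermediate
9 | lithium 2-[2-(tert-butoxycarbonyl)-3-methoxy-5-methylphenoxy]-1-methoxyethen-1-olate (drawn chelated, OLi and OAr cis; not isolated) | [Li+].[O-]/C(OC)=C\Oc1cc(C)cc(OC)c1C(=O)OC(C)(C)C | intermediate
10 | 4-tert-butyl 1-methyl 2-[2-(tert-butoxycarbonyl)-3-methoxy-5-methylphenoxy]-3-(2-oxopropyl)butanedioate (diastereomer mixture, present as its enolate, drawn neutral; not isolated) | COC(=O)C(Oc1cc(C)cc(OC)c1C(=O)OC(C)(C)C)C(CC(C)=O)C(=O)OC(C)(C)C | intermediate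
11 | tert-butyl trans-2-[2-(tert-butoxycarbonyl)-3-methoxy-5-methylphenoxy]-3,5-dioxocyclohexane-1-carboxylate (racemic, one enantiomer drawn) | O=C1CC(=O)[C@@H](Oc2cc(C)cc(OC)c2C(=O)OC(C)(C)C)[C@H](C(=O)OC(C)(C)C)C1 | intermediate
12 | tert-butyl trans-4,4-dichloro-2-[2-(tert-butoxycarbonyl)-3-methoxy-5-methylphenoxy]-3,5-dioxocyclohexane-1-carboxylate (racemic, one enantiomer drawn) | O=C1C(Cl)(Cl)C(=O)[C@@H](Oc2cc(C)cc(OC)c2C(=O)OC(C)(C)C)[C@H](C(=O)OC(C)(C)C)C1 | intermediate
13 | tert-butyl 2-[2-(tert-butoxycarbonyl)-3-methoxy-5-methylphenoxy]-4-chloro-3,5-dihydroxybenzoate | CC(C)(C)OC(=O)c1cc(O)c(Cl)c(O)c1Oc1cc(C)cc(OC)c1C(=O)OC(C)(C)C | intermediate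
14 | tert-butyl 2-[2-(tert-butoxycarbonyl)-3-methoxy-5-methylphenoxy]-4-chloro-3-hydroxy-5-methoxybenzoate | CC(C)(C)OC(=O)c1cc(OC)c(Cl)c(O)c1Oc1cc(C)cc(OC)c1C(=O)OC(C)(C)C | intermediate
15 | 2-(2-carboxy-3-hydroxy-5-methylphenoxy)-4-chloro-3-hydroxy-5-methoxybenzoic acid | COc1cc(C(=O)O)c(Oc2cc(C)cc(O)c2C(=O)O)c(O)c1Cl | target

**Step count**
Total steps: 9. Longest linear sequence: 8 (steps 1, 2, 3, 5, 6, 7, 8, 9).

**Steps most likely to fail**

**Step 5.**
- Risks:
  - The hard lithium enolate may add 1,2 to the ketone.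
  - It may merely deprotonate the methyl ketone, so that the enone oligomerises.
  - It may acylate itself on the ring B ester.
  - Under KOtBu, an a3 ester enolate may expel the aryloxide.
- Fallback: a neutral conjugate addition, with the two bond formations separated.
  - It sets out from 5. Enolisation with LiN(iPr)2 in the presence of Me3SiCl (internal quench, THF, −78 °C) gives tert-butyl 2-methoxy-6-{[2-methoxy-2-(trimethylsilyloxy)ethenyl]oxy}-4-methylbenzoate F1.
  - A Mukaiyama–Michael addition of the ketene acetal to 8 follows (Sc(OTf)3, 10 mol %, CH2Cl2, −40 to 0 °C). The Lewis acid sits on the more basic ketone and so reinforces attack beta to it. After aqueous work-up, 10 is obtained and is now isolated.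
  - Treating 10 with KOtBu (1.1 equiv) in THF–tBuOH at 0 °C effects the Dieckmann closure, and the route is rejoined at 11.

**Step 7.**
- Risks:
  - Positive chlorine may be transferred from a6 to the electron-rich ring B or to a2 of the freshly formed resorcinol.
  - The aryloxide may be expelled from a4.
  - The dichlorodione may suffer hydrolytic ring cleavage.
- Fallback: chlorination is separated from oxidation.
  - It sets out from 11. One equivalent of NCS (CH2Cl2, 0 °C) gives tert-butyl trans-4-chloro-2-[2-(tert-butoxycarbonyl)-3-methoxy-5-methylphenoxy]-3,5-dioxocyclohexane-1-carboxylate F2.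
  - Soft double enolisation (TBSOTf, 2.5 equiv, Et3N, CH2Cl2, 0 °C) gives tert-butyl 3,5-bis(tert-butyldimethylsilyloxy)-4-chloro-2-[2-(tert-butoxycarbonyl)-3-methoxy-5-methylphenoxy]cyclohexa-2,4-diene-1-carboxylate F3.
  - Dehydrogenation of this cyclohexadiene with DDQ (1.1 equiv, 2,6-lutidine, toluene, rt) gives tert-butyl 3,5-bis(tert-butyldimethylsilyloxy)-4-chloro-2-[2-(tert-butoxycarbonyl)-3-methoxy-5-methylphenoxy]benzoate F4.
  - Bu4NF/AcOH in THF at 0 °C removes both silyl groups, and the route is rejoined at 13.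

**Step 8.**
- Risks:
  - Discrimination between the two phenols may be poor.
  - Double methylation may occur.
  - Base may induce a Smiles migration of ring B from the a4 oxygen to the a5 oxygen.
- Fallback: a protecting-group relay, in which a bulky reagent makes the steric choice.
  - It sets out from 13. TIPSCl and imidazole (DMF, 0 °C) silylate only the open a1 hydroxyl, giving tert-butyl 2-[2-(tert-butoxycarbonyl)-3-methoxy-5-methylphenoxy]-4-chloro-3-hydroxy-5-(triisopropylsilyloxy)benzoate F5.
  - MOMCl and iPr2NEt (CH2Cl2, rt) cap a5–OH, giving tert-butyl 2-[2-(tert-butoxycarbonyl)-3-methoxy-5-methylphenoxy]-4-chloro-3-(methoxymethoxy)-5-(triisopropylsilyloxy)benzoate F6.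
  - Bu4NF (THF, 0 °C) frees tert-butyl 2-[2-(tert-butoxycarbonyl)-3-methoxy-5-methylphenoxy]-4-chloro-5-hydroxy-3-(methoxymethoxy)benzoate F7.
  - MeI and K2CO3 (DMF, rt), now without any selectivity demand, give tert-butyl 2-[2-(tert-butoxycarbonyl)-3-methoxy-5-methylphenoxy]-4-chloro-5-methoxy-3-(methoxymethoxy)benzoate F8.
  - The BCl3 conditions of step 9 also cleave the acetal, so the route is rejoined at 15.

**Further compounds**
F1 | step 5 | tert-butyl 2-methoxy-6-{[2-methoxy-2-(trimethylsilyloxy)ethenyl]oxy}-4-methylbenzoate | C[Si](C)(C)O/C(OC)=C\Oc1cc(C)cc(OC)c1C(=O)OC(C)(C)C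
F2 | step 7 | tert-butyl trans-4-chloro-2-[2-(tert-butoxycarbonyl)-3-methoxy-5-methylphenoxy]-3,5-dioxocyclohexane-1-carboxylate (racemic, drawn as diketo tautomer) | O=C1C(Cl)C(=O)[C@@H](Oc2cc(C)cc(OC)c2C(=O)OC(C)(C)C)[C@H](C(=O)OC(C)(C)C)C1
F3 | step 7 | tert-butyl 3,5-bis(tert-butyldimethylsilyloxy)-4-chloro-2-[2-(tert-butoxycarbonyl)-3-methoxy-5-methylphenoxy]cyclohexa-2,4-diene-1-carboxylate (racemic) | CC(C)(C)OC(=O)C1CC(O[Si](C)(C)C(C)(C)C)=C(Cl)C(O[Si](C)(C)C(C)(C)C)=C1Oc1cc(C)cc(OC)c1C(=O)OC(C)(C)C
F4 | step 7 | tert-butyl 3,5-bis(tert-butyldimethylsilyloxy)-4-chloro-2-[2-(tert-butoxycarbonyl)-3-methoxy-5-methylphenoxy]benzoate | CC(C)(C)OC(=O)c1cc(O[Si](C)(C)C(C)(C)C)c(Cl)c(O[Si](C)(C)C(C)(C)C)c1Oc1cc(C)cc(OC)c1C(=O)OC(C)(C)C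
F5 | step 8 | tert-butyl 2-[2-(tert-butoxycarbonyl)-3-methoxy-5-methylphenoxy]-4-chloro-3-hydroxy-5-(triisopropylsilyloxy)benzoate | CC(C)(C)OC(=O)c1cc(O[Si](C(C)C)(C(C)C)C(C)C)c(Cl)c(O)c1Oc1cc(C)cc(OC)c1C(=O)OC(C)(C)C
F6 | step 8 | tert-butyl 2-[2-(tert-butoxycarbonyl)-3-methoxy-5-methylphenoxy]-4-chloro-3-(methoxymethoxy)-5-(triisopropylsilyloxy)benzoate | CC(C)(C)OC(=O)c1cc(O[Si](C(C)C)(C(C)C)C(C)C)c(Cl)c(OCOC)c1Oc1cc(C)cc(OC)c1C(=O)OC(C)(C)C
F7 | step 8 | tert-butyl 2-[2-(tert-butoxycarbonyl)-3-methoxy-5-methylphenoxy]-4-chloro-5-hydroxy-3-(methoxymethoxy)benzoate | CC(C)(C)OC(=O)c1cc(O)c(Cl)c(OCOC)c1Oc1cc(C)cc(OC)c1C(=O)OC(C)(C)C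
F8 | step 8 | tert-butyl 2-[2-(tert-butoxycarbonyl)-3-methoxy-5-methylphenoxy]-4-chloro-5-methoxy-3-(methoxymethoxy)benzoate | CC(C)(C)OC(=O)c1cc(OC)c(Cl)c(OCOC)c1Oc1cc(C)cc(OC)c1C(=O)OC(C)(C)C
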